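The quinone ring (C1=O, C2–OH, C3–hexadecyl, C4=O, C5–OMe, C6–H) is disconnected at C4–C5. The feature exploited is that the contiguous arc C1–C2–C3–C4 carries the substitution of a squarate four-membered ring, while C5=C6 is methoxyacetylene. The precursor is a 4-hydroxy-4-(methoxyethynyl)cyclobutenone bearing hexadecyl at C2 and tert-butoxy at C3 (cyclobutenone numbering). Heating opens its strained ring to an enynylketene that recloses through C4–C5. The six-membered ring, all four substituents and the quinone oxidation level thus arrive in one operation. The 2,5-oxygen pattern is set beforehand by carbonyl-selective acetylide addition. tert-Butyl masks the C2 hydroxyl and is removed by acid without touching the C5 methyl ether.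

Key step: step 5

Remark: the side chain is read as unbranched hexadecyl. The target has no stereocenter; the only stereocenter on the route (the carbinol carbon of the key-step precursor) forms racemic and is erased by the ring expansion.

Step 1
Reactants: 1 squaric acid
Product: 2 disilver squarate (Ag2C4O4)
Conditions: AgNO3 (2 equiv), H2O, rt, dark; filter, wash, dry in vacuo
Reagents that add atoms: silver nitrate (AgNO3), [Ag+].[O-][N+](=O)[O-]
Why: Salt metathesis, in which the strong diacid 1 should give a disilver salt that is practically insoluble in water and is collected by filtration.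

Step 2
Reactants: 2 disilver squarate (Ag2C4O4)
Product: 3 di-tert-butyl squarate (3,4-di-tert-butoxycyclobut-3-ene-1,2-dione)
Conditions: t-BuCl (excess), Et2O, rt, dark; filter through Celite, crystallise from pentane
Reagents that add atoms: tert-butyl chloride, CC(C)(C)Cl
Why: Silver-assisted SN1 O-alkylation, in which halide abstraction delivers the tert-butyl cation to the squarate oxygens and precipitation of AgCl drives the reaction, avoiding the Fischer-type esterification that fails with tert-butanol.

Step 3
Reactants: 3 di-tert-butyl squarate; 4 1-bromohexadecane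
Product: 8 3-tert-butoxy-4-hexadecylcyclobut-3-ene-1,2-dione, via hexadecylmagnesium bromide 5 (not isolated), via bromomagnesium alkoxide adduct 6 (not isolated), via tertiary trifluoroacetate 7 (not isolated)
Conditions: 4, Mg, THF, 45 °C; then 3, THF, −78 → −40 °C; (CF3CO)2O, −78 → 0 °C; aq NaHCO3
Reagents that add atoms: none
Why: Grignard 1,2-addition to one of the two equivalent squarate carbonyls stops after one addition because the remaining carbonyl is a vinylogous ester, and O-trifluoroacetylation then lets the tertiary centre ionise to an alkoxy-stabilised cyclobutenyl cation that sheds one tert-butyl group as its trifluoroacetate (1,3-carbonyl transposition), without the aqueous mineral acid that would also strip the second tert-butyl group.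

Step 4
Reactants: 8 3-tert-butoxy-4-hexadecylcyclobut-3-ene-1,2-dione; 9 chloroacetaldehyde dimethyl acetal
Product: 11 (±)-3-tert-butoxy-2-hexadecyl-4-hydroxy-4-(methoxyethynyl)cyclobut-2-en-1-one, via lithium methoxyacetylide 10 (not isolated)
Conditions: 9, LiNEt2 (3 equiv, from n-BuLi and Et2NH), THF, 0 °C; then 8, −78 °C; sat. aq NH4Cl at −78 °C; Et3N-deactivated SiO2 or used crude
Reagents that add atoms: none
Why: Two E2 eliminations and a deprotonation convert the chloroacetal into the alkoxyacetylide, whose 1,2-carbonyl addition should go to the ketone-like carbonyl next to the tert-butoxy-bearing carbon because the other carbonyl is deactivated as a vinylogous ester, and the new carbinol centre forms racemic, which does not matter since step 5 erases it.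

Step 5
Reactants: 11 (±)-3-tert-butoxy-2-hexadecyl-4-hydroxy-4-(methoxyethynyl)cyclobut-2-en-1-one
Product: 14 2-tert-butoxy-3-hexadecyl-5-methoxy-1,4-benzoquinone, via enynylketene 12 (not isolated), via aryl/phenoxyl diradical 13 (not isolated)
Conditions: toluene (0.02 M, degassed), 110 °C, Ar, base-washed glassware
Reagents that add atoms: none
Why: Heating drives a conrotatory 4π electrocyclic opening of the bond between the ketone and carbinol carbons of 11, and the donor hydroxyl turns outward (torquoselectivity), so the methoxyethynyl arm of enynylketene 12 faces the ketene. The ketene carbon then bonds to the distal, methoxy-bearing alkyne carbon (new C4–C5 bond; the one ring formed closes in a 6-endo-dig sense) to give the aryl/phenoxyl diradical 13, and passage of the hydroxyl hydrogen to the C6 radical centre furnishes quinone 14 without any oxidant. This is the Moore rearrangement of 4-alkynyl-4-hydroxycyclobutenones, a reaction type established for 3-tert-butoxy members of the class as well. No stereocenter is created, and the racemic carbinol centre of 11 ends as the planar C1 carbonyl, while the former ketone carbon next to the hexadecyl-bearing carbon becomes C4, so the regiochemistry is already locked in 11. The selectivity required is six-ring against five-ring closure (bonding to the proximal alkyne carbon): the aromatic stabilisation of 13 and the small steric demand of methoxy at the reacting terminus favour the six-membered ring, whereas the oxygen lone pair can stabilise the exocyclic vinyl centre of the five-ring path, which is why an apolar solvent, dilution and acid-free glassware are specified and why the route places its risk here. A methyl ynol ether has no β-hydrogen, so the retro-ene loss of alkene that ethyl ynol ethers suffer at this temperature cannot intervene.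

Step 6
Reactants: 14 2-tert-butoxy-3-hexadecyl-5-methoxy-1,4-benzoquinone
Product: 15 2-hydroxy-3-hexadecyl-5-methoxy-1,4-benzoquinone (target)
Conditions: CF3CO2H, CH2Cl2, 0 °C → rt
Reagents that add atoms: none
Why: Acidolysis (E1-type cleavage) of the tert-butyl vinylogous ester should release isobutene and the C2 hydroxyl, while the C5 methyl ether cannot leave as a stable cation and no water is present to hydrolyse it.

Compound list
1 | squaric acid | OC1=C(O)C(=O)C1=O | starting material
2 | disilver squarate (Ag2C4O4) | [Ag+].[Ag+].[O-]C1=C([O-])C(=O)C1=O | intermediate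
3 | di-tert-butyl squarate | CC(C)(C)OC1=C(OC(C)(C)C)C(=O)C1=O | intermediate
4 | 1-bromohexadecane | CCCCCCCCCCCCCCCCBr | starting material
5 | hexadecylmagnesium bromide | CCCCCCCCCCCCCCCC[Mg]Br | intermediate (not isolated)
6 | bromomagnesium alkoxide of (±)-2,3-di-tert-butoxy-4-hexadecyl-4-hydroxycyclobut-2-en-1-one | CCCCCCCCCCCCCCCCC1(O[Mg]Br)C(OC(C)(C)C)=C(OC(C)(C)C)C1=O | intermediate (not isolated)
7 | (±)-2,3-di-tert-butoxy-1-hexadecyl-4-oxocyclobut-2-en-1-yl trifluoroacetate | CCCCCCCCCCCCCCCCC1(OC(=O)C(F)(F)F)C(OC(C)(C)C)=C(OC(C)(C)C)C1=O | intermediate (not isolated)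
8 | 3-tert-butoxy-4-hexadecylcyclobut-3-ene-1,2-dione | CCCCCCCCCCCCCCCCC1=C(OC(C)(C)C)C(=O)C1=O | intermediate
9 | chloroacetaldehyde dimethyl acetal | COC(CCl)OC | starting material
10 | lithium methoxyacetylide | [Li]C#COC | intermediate (not isolated)
11 | (±)-3-tert-butoxy-2-hexadecyl-4-hydroxy-4-(methoxyethynyl)cyclobut-2-en-1-one | CCCCCCCCCCCCCCCCC1=C(OC(C)(C)C)C(O)(C#COC)C1=O | intermediate
12 | (3Z)-3-tert-butoxy-2-hexadecyl-4-hydroxy-6-methoxyhexa-1,3-dien-5-yn-1-one (enynylketene) | CCCCCCCCCCCCCCCCC(=C=O)/C(OC(C)(C)C)=C(/O)C#COC | intermediate (not isolated)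
13 | six-membered aryl/phenoxyl diradical (oxyl at C4, carbon radical at C6, hydroxyl at C1) | CCCCCCCCCCCCCCCCc1c([O])c(OC)[c]c(O)c1OC(C)(C)C | intermediate (not isolated)
14 | 2-tert-butoxy-3-hexadecyl-5-methoxy-1,4-benzoquinone | CCCCCCCCCCCCCCCCC1=C(OC(C)(C)C)C(=O)C=C(OC)C1=O | intermediate
15 | 2-hydroxy-3-hexadecyl-5-methoxy-1,4-benzoquinone | CCCCCCCCCCCCCCCCC1=C(O)C(=O)C=C(OC)C1=O | target

Total step count: 6. Longest linear sequence: 6 steps (1 → 2 → 3 → 8 → 11 → 14 → 15). Compounds 4 and 9 enter as purchased side inputs.

Steps most likely to fail

1. Step 5.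
- What may go wrong: the ketene carbon may bond to the proximal alkyne carbon, so that a five-membered ring closes, because the methoxy oxygen stabilises the exocyclic centre of that path. Traces of acid may also trigger a Meyer–Schuster-type rearrangement of the ynol ether carbinol, or thermal loss of the tert-butyl group.
- Fallback, from 11 back to 14: the triple bond of 11 is semihydrogenated (H2, Pd/CaCO3 poisoned with Pb(OAc)2, quinoline, EtOAc), as in the Arens–van Dorp sequence. This gives (±)-3-tert-butoxy-2-hexadecyl-4-hydroxy-4-[(Z)-2-methoxyethenyl]cyclobut-2-en-1-one F1.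
- Heating in toluene opens this compound to a dienylketene. Its only closure is a 6π electrocyclisation between the same two carbons (C4 and C5), and tautomerisation then gives 2-tert-butoxy-3-hexadecyl-5-methoxybenzene-1,4-diol F2.
- Oxidation with Ag2O in Et2O returns to 14.

2. Step 4.
- What may go wrong: the elimination of the chloroacetal may be incomplete. Diethylamine or methoxide may compete by addition–elimination at the tert-butoxy-bearing ring carbon. Acid may induce rearrangement of the product during work-up.
- Fallback, from 9 back to 11: acetylide 10, generated as before, is trapped with Bu3SnCl and distilled to give tributyl(methoxyethynyl)stannane F3.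
- Tin–lithium exchange with n-BuLi in THF at −78 °C regenerates 10 free of amine and alkoxide, beside inert tetrabutylstannane. Dione 8 is then added to give 11.

3. Step 3.
- What may go wrong: the second tert-butyl group may be lost under the acidic by-products of the transposition. The poorly soluble long-chain Grignard reagent may add sluggishly at low temperature, and β-hydride reduction of the carbonyl may compete.
- Fallback, from 5 back to 8: the chain is first attached to a robust ester and the protecting group is exchanged afterwards. Reagent 5 adds to purchased diisopropyl squarate (CC(C)OC1=C(OC(C)C)C(=O)C1=O) in THF at −78 °C, with an NH4Cl quench, to give (±)-4-hexadecyl-4-hydroxy-2,3-diisopropoxycyclobut-2-en-1-one F4.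
- Catalytic concentrated HCl in CH2Cl2 transposes it to 3-hexadecyl-4-isopropoxycyclobut-3-ene-1,2-dione F5.
- Aqueous HCl in THF at reflux hydrolyses the vinylogous ester to 3-hexadecyl-4-hydroxycyclobut-3-ene-1,2-dione F6.
- AgNO3 in water precipitates silver 2-hexadecyl-3,4-dioxocyclobut-1-en-1-olate F7. Its two reactive oxygens are equivalent, so t-BuCl in Et2O should give 8 in the manner of step 2.

Further compounds
F1 | step 5 | (±)-3-tert-butoxy-2-hexadecyl-4-hydroxy-4-[(Z)-2-methoxyethenyl]cyclobut-2-en-1-one | CCCCCCCCCCCCCCCCC1=C(OC(C)(C)C)C(O)(/C=C\OC)C1=O
F2 | step 5 | 2-tert-butoxy-3-hexadecyl-5-methoxybenzene-1,4-diol | CCCCCCCCCCCCCCCCc1c(O)c(OC)cc(O)c1OC(C)(C)C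
F3 | step 4 | tributyl(methoxyethynyl)stannane | CCCC[Sn](CCCC)(CCCC)C#COC
F4 | step 3 | (±)-4-hexadecyl-4-hydroxy-2,3-diisopropoxycyclobut-2-en-1-one | CCCCCCCCCCCCCCCCC1(O)C(OC(C)C)=C(OC(C)C)C1=O
F5 | step 3 | 3-hexadecyl-4-isopropoxycyclobut-3-ene-1,2-dione | CCCCCCCCCCCCCCCCC1=C(OC(C)C)C(=O)C1=O
F6 | step 3 | 3-hexadecyl-4-hydroxycyclobut-3-ene-1,2-dione | CCCCCCCCCCCCCCCCC1=C(O)C(=O)C1=O
F7 | step 3 | silver 2-hexadecyl-3,4-dioxocyclobut-1-en-1-olate (AgC20H35O3) | [Ag+].CCCCCCCCCCCCCCCCC1=C([O-])C(=O)C1=O
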